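Everything rests on the disconnection between C15, the acetoxy-bearing carbon, and C14, the chain methylene next to it. C15 carries oxygen and adjoins C16, the fully substituted methyl-bearing carbon of the γ-lactone ring, so it can enter at the acyl level without enolisation or epimerisation towards the ring. In the key step the polarity of C14 is reversed by zinc insertion into a primary iodide that holds the whole furyl diene chain (C10 silyl-protected), and the alkylzinc is acylated under palladium catalysis by the acid chloride of the preformed (S)-lactone acid derived from linalool. One operation thus unites both fragments as a C15 ketone, which a reagent-controlled reduction then converts into the R carbinol.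

Key step: step 12

Remark (atom numbering): furan carbons C1–C4, chain C5–C15 (C10 is the carbinol, C15 the acetoxy carbon), lactone carbons C16–C19 (C16 quaternary, C19 carbonyl).
Remark (assumption): (S)-(+)-linalool is taken as purchasable in high enantiomeric purity; its carbinol centre is carried unchanged into C16.

Step 1
Reactants: 1 4-(tert-butyldimethylsilyloxy)but-1-yne
Product: 4 (E)-5-(tert-butyldimethylsilyloxy)-3-methylpent-2-en-1-ol, via alkenyldimethylalane 2 (not isolated), via lithium alkenylaluminate 3 (not isolated)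
Conditions: Me3Al, Cp2ZrCl2 (25 mol%), CH2Cl2, 0 °C to rt; then n-BuLi, THF, −78 °C; then (CH2O)n, −78 °C to rt
Reagents that add atoms: trimethylaluminium (C[Al](C)C); paraformaldehyde as formaldehyde (C=O)
Why: Zirconium-catalysed Negishi carboalumination adds methyl and aluminium syn across the terminal alkyne with the metal on the terminal carbon, and the derived aluminate should capture formaldehyde with retention, which fixes the E geometry of the C11=C12 double bond.

Step 2
Reactants: 4 (E)-5-(tert-butyldimethylsilyloxy)-3-methylpent-2-en-1-ol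
Product: 5 (E)-5-(tert-butyldimethylsilyloxy)-3-methylpent-2-enal
Conditions: MnO2 (activated), CH2Cl2, rt
Reagents that add atoms: none
Why: Activated MnO2 should oxidise the allylic alcohol selectively to the enal without touching the silyl ether or the double-bond geometry (allylic oxidation).

Step 3
Reactants: 5 (E)-5-(tert-butyldimethylsilyloxy)-3-methylpent-2-enal
Product: 6 (4S,5E)-8-(tert-butyldimethylsilyloxy)-6-methyloct-5-en-1-yn-4-ol
Conditions: allenylboronic acid pinacol ester (1.5 equiv), (S)-TRIP phosphoric acid (10 mol%), 4 Å MS, toluene, 0 °C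
Reagents that add atoms: allenylboronic acid pinacol ester (C=C=CB1OC(C)(C)C(C)(C)O1)
Why: Chiral phosphoric acid-catalysed propargylation with the allenylboronate runs through a six-membered cyclic transition state in which the (S)-configured acid should direct the propargyl group to the Si face of the aldehyde, which sets C10 as S.

Step 4
Reactants: 6 (4S,5E)-8-(tert-butyldimethylsilyloxy)-6-methyloct-5-en-1-yn-4-ol
Product: 7 (4S,5E)-8-(tert-butyldimethylsilyloxy)-4-(tert-butyldiphenylsilyloxy)-6-methyloct-5-en-1-yne
Conditions: TBDPSCl, imidazole, DMAP (cat.), DMF, rt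
Reagents that add atoms: tert-butyldiphenylsilyl chloride (CC(C)(C)[Si](Cl)(c1ccccc1)c1ccccc1)
Why: Silylation of the secondary alcohol gives a robust ether that should survive the later selective cleavage of the primary TBS group, with the C10 configuration untouched (silyl protection).

Step 5
Reactants: 7 (4S,5E)-8-(tert-butyldimethylsilyloxy)-4-(tert-butyldiphenylsilyloxy)-6-methyloct-5-en-1-yne
Product: 9 (1E,4S,5E)-8-(tert-butyldimethylsilyloxy)-4-(tert-butyldiphenylsilyloxy)-1-iodo-2,6-dimethylocta-1,5-diene, via alkenyldimethylalane 8 (not isolated)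
Conditions: Me3Al, Cp2ZrCl2 (20 mol%), H2O (1 equiv), CH2Cl2, −20 °C to rt; then I2, THF, −20 to 0 °C
Reagents that add atoms: trimethylaluminium (C[Al](C)C); iodine (II)
Why: Zirconium-catalysed syn-carboalumination of the terminal alkyne followed by iodinolysis with retention should give the E-configured 2-methylalkenyl iodide that defines the C7=C8 geometry (Negishi carboalumination–iodination).

Step 6
Reactants: 10 furan-3-carbaldehyde
Product: 11 3-vinylfuran
Conditions: Ph3PCH3Br, n-BuLi, THF, 0 °C to rt
Reagents that add atoms: methyltriphenylphosphonium bromide ([Br-].C[P+](c1ccccc1)(c1ccccc1)c1ccccc1)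
Why: Wittig methylenation of the aldehyde should give the terminal alkene, which is handled as a solution because of its volatility.

Step 7
Reactants: 9 (1E,4S,5E)-8-(tert-butyldimethylsilyloxy)-4-(tert-butyldiphenylsilyloxy)-1-iodo-2,6-dimethylocta-1,5-diene; 11 3-vinylfuran
Product: 13 3-[(3E,6S,7E)-10-(tert-butyldimethylsilyloxy)-6-(tert-butyldiphenylsilyloxy)-4,8-dimethyldeca-3,7-dienyl]furan, via B-(furylethyl)-9-BBN 12 (not isolated)
Conditions: 11, 9-BBN, THF, 0 °C to rt; then 9, Pd(dppf)Cl2 (5 mol%), AsPh3, Cs2CO3, DMF/THF/H2O, rt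
Reagents that add atoms: none
Why: Anti-Markovnikov hydroboration of the vinylfuran gives a primary alkylborane that should undergo B-alkyl Suzuki–Miyaura coupling with the alkenyl iodide with retention of the E geometry.

Step 8
Reactants: 13 3-[(3E,6S,7E)-10-(tert-butyldimethylsilyloxy)-6-(tert-butyldiphenylsilyloxy)-4,8-dimethyldeca-3,7-dienyl]furan
Product: 14 (3E,5S,7E)-5-(tert-butyldiphenylsilyloxy)-10-(furan-3-yl)-3,7-dimethyldeca-3,7-dien-1-ol
Conditions: HF·pyridine, pyridine, THF, 0 °C
Reagents that add atoms: none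
Why: Buffered HF·pyridine cleaves the unhindered primary TBS ether much faster than the secondary TBDPS ether, so only the C14 hydroxyl should be released (selective desilylation).

Step 9
Reactants: 14 (3E,5S,7E)-5-(tert-butyldiphenylsilyloxy)-10-(furan-3-yl)-3,7-dimethyldeca-3,7-dien-1-ol
Product: 15 3-[(3E,6S,7E)-6-(tert-butyldiphenylsilyloxy)-10-iodo-4,8-dimethyldeca-3,7-dienyl]furan
Conditions: PPh3, I2, imidazole, CH2Cl2, 0 °C to rt
Reagents that add atoms: iodine (II)
Why: Appel-type iodination converts the primary alcohol into the iodide by SN2 displacement of the alkoxyphosphonium group under near-neutral conditions that the furan and the allylic silyl ether should tolerate.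

Step 10
Reactants: 16 (S)-(+)-linalool
Product: 17 (2S)-2-methyl-5-oxotetrahydrofuran-2-carboxylic acid
Conditions: RuCl3·xH2O (2 mol%), NaIO4 (excess), CCl4/MeCN/H2O, rt; acidic work-up
Reagents that add atoms: sodium periodate ([Na+].[O-]I(=O)(=O)=O); water (O)
Why: RuO4 formed from RuCl3 and NaIO4 should cleave both alkenes to carboxylic acids and the tertiary γ-hydroxy acid lactonises on acidic work-up, so the carbinol stereocentre of 16 is carried unchanged into C16 as S (oxidative alkene cleavage followed by lactonisation).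

Step 11
Reactants: 17 (2S)-2-methyl-5-oxotetrahydrofuran-2-carboxylic acid
Product: 18 (2S)-2-methyl-5-oxotetrahydrofuran-2-carbonyl chloride
Conditions: (COCl)2, DMF (cat.), CH2Cl2, 0 °C to rt
Reagents that add atoms: oxalyl chloride (ClC(=O)C(Cl)=O)
Why: Oxalyl chloride with catalytic DMF converts the acid into the acid chloride through a chloroiminium species, and the quaternary α-carbon cannot epimerise (acid chloride formation).

Step 12
Reactants: 15 3-[(3E,6S,7E)-6-(tert-butyldiphenylsilyloxy)-10-iodo-4,8-dimethyldeca-3,7-dienyl]furan; 18 (2S)-2-methyl-5-oxotetrahydrofuran-2-carbonyl chloride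
Product: 20 (5S)-5-[(4E,6S,8E)-6-(tert-butyldiphenylsilyloxy)-11-(furan-3-yl)-4,8-dimethylundeca-4,8-dienoyl]-5-methyldihydrofuran-2(3H)-one, via alkylzinc iodide 19 (not isolated)
Conditions: 15, Zn dust (activated with 1,2-dibromoethane and TMSCl), LiCl, THF, 25–40 °C; then 18, Pd(PPh3)4 (5 mol%), THF, 0 °C to rt
Reagents that add atoms: none
Why: Zinc inserts into the primary C14–I bond of 15, which reverses the polarity of C14 and gives alkylzinc iodide 19; zerovalent palladium then adds into the C15–Cl bond of 18, the alkyl group passes from zinc to palladium and reductive elimination forms the C14–C15 bond of ketone 20. The closest known reaction type is the Negishi acylation of alkylzinc halides with acid chlorides, to which the Fukuyama thioester coupling is closely related. No ring is closed, and the γ-lactone of 18 is carried through intact. No stereocentre is formed: C16 has no hydrogen and cannot epimerise, C10 is remote, and C15 is deliberately left at the ketone level because the methyl and ring-methylene groups on C16 would give an aldehyde too little facial bias, so its configuration is set by reagent control in step 13. The step needs chemoselectivity for the acid chloride over the lactone carbonyl, the silyl ether and the furan, and it must avoid β-hydride elimination and over-addition to the ketone. The low basicity and nucleophilicity of the alkylzinc, the much faster oxidative addition at the acyl chloride and the rapid reductive elimination from the acyl(alkyl)palladium species should secure this.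

Step 13
Reactants: 20 (5S)-5-[(4E,6S,8E)-6-(tert-butyldiphenylsilyloxy)-11-(furan-3-yl)-4,8-dimethylundeca-4,8-dienoyl]-5-methyldihydrofuran-2(3H)-one
Product: 21 (5S)-5-[(1R,4E,6S,8E)-6-(tert-butyldiphenylsilyloxy)-11-(furan-3-yl)-1-hydroxy-4,8-dimethylundeca-4,8-dienyl]-5-methyldihydrofuran-2(3H)-one
Conditions: (S)-2-methyl-CBS-oxazaborolidine (20 mol%), catecholborane, toluene, −78 °C; pH 7 buffer work-up
Reagents that add atoms: none
Why: Corey–Bakshi–Shibata reduction distinguishes the fully substituted C16 flank from the methylene flank of the ketone, so the (S)-oxazaborolidine should deliver hydride to the Si face of C15 and set it as R under reagent control, while catecholborane at low temperature should leave the trisubstituted alkenes and the lactone untouched.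

Step 14
Reactants: 21 (5S)-5-[(1R,4E,6S,8E)-6-(tert-butyldiphenylsilyloxy)-11-(furan-3-yl)-1-hydroxy-4,8-dimethylundeca-4,8-dienyl]-5-methyldihydrofuran-2(3H)-one
Product: 22 (1R,4E,6S,8E)-6-(tert-butyldiphenylsilyloxy)-11-(furan-3-yl)-4,8-dimethyl-1-[(2S)-2-methyl-5-oxotetrahydrofuran-2-yl]undeca-4,8-dienyl acetate
Conditions: Ac2O, pyridine, DMAP (cat.), CH2Cl2, rt
Reagents that add atoms: acetic anhydride (CC(=O)OC(C)=O)
Why: DMAP-catalysed acylation with acetic anhydride should esterify the hindered secondary C15 alcohol with retention of configuration and thereby also block translactonisation.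

Step 15
Reactants: 22 (1R,4E,6S,8E)-6-(tert-butyldiphenylsilyloxy)-11-(furan-3-yl)-4,8-dimethyl-1-[(2S)-2-methyl-5-oxotetrahydrofuran-2-yl]undeca-4,8-dienyl acetate
Product: 23 15-acetylirciformonin B
Conditions: TBAF, AcOH, THF, rt
Reagents that add atoms: none
Why: Fluoride cleaves the Si–O bond of the TBDPS ether, and buffering with acetic acid should keep the medium mild enough for the acetate, the lactone and the allylic alcohol, with the C10 configuration untouched (desilylation).

Compound list
1 | 4-(tert-butyldimethylsilyloxy)but-1-yne | C#CCCO[Si](C)(C)C(C)(C)C | starting material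
2 | (E)-[4-(tert-butyldimethylsilyloxy)-2-methylbut-1-enyl]dimethylalane (formed in the flask) | CC(C)(C)[Si](C)(C)OCC/C(C)=C/[Al](C)C | intermediate
3 | lithium butyl[(E)-4-(tert-butyldimethylsilyloxy)-2-methylbut-1-enyl]dimethylaluminate (formed in the flask) | [Li+].CC(C)(C)[Si](C)(C)OCC/C(C)=C/[Al-](C)(C)CCCC | intermediate
4 | (E)-5-(tert-butyldimethylsilyloxy)-3-methylpent-2-en-1-ol | CC(C)(C)[Si](C)(C)OCC/C(C)=C/CO | intermediate
5 | (E)-5-(tert-butyldimethylsilyloxy)-3-methylpent-2-enal | CC(C)(C)[Si](C)(C)OCC/C(C)=C/C=O | intermediate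
6 | (4S,5E)-8-(tert-butyldimethylsilyloxy)-6-methyloct-5-en-1-yn-4-ol | CC(C)(C)[Si](C)(C)OCC/C(C)=C/[C@@H](O)CC#C | intermediate
7 | (4S,5E)-8-(tert-butyldimethylsilyloxy)-4-(tert-butyldiphenylsilyloxy)-6-methyloct-5-en-1-yne | CC(C)(C)[Si](C)(C)OCC/C(C)=C/[C@@H](O[Si](c1ccccc1)(c1ccccc1)C(C)(C)C)CC#C | intermediate
8 | [(1E,4S,5E)-8-(tert-butyldimethylsilyloxy)-4-(tert-butyldiphenylsilyloxy)-2,6-dimethylocta-1,5-dienyl]dimethylalane (formed in the flask) | CC(C)(C)[Si](C)(C)OCC/C(C)=C/[C@@H](O[Si](c1ccccc1)(c1ccccc1)C(C)(C)C)C/C(C)=C/[Al](C)C | intermediate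
9 | (1E,4S,5E)-8-(tert-butyldimethylsilyloxy)-4-(tert-butyldiphenylsilyloxy)-1-iodo-2,6-dimethylocta-1,5-diene | CC(C)(C)[Si](C)(C)OCC/C(C)=C/[C@@H](O[Si](c1ccccc1)(c1ccccc1)C(C)(C)C)C/C(C)=C/I | intermediate
10 | furan-3-carbaldehyde | O=Cc1ccoc1 | starting material
11 | 3-vinylfuran | C=Cc1ccoc1 | intermediate
12 | 9-[2-(furan-3-yl)ethyl]-9-borabicyclo[3.3.1]nonane (formed in the flask) | c1occc1CCB1C2CCCC1CCC2 | intermediate
13 | 3-[(3E,6S,7E)-10-(tert-butyldimethylsilyloxy)-6-(tert-butyldiphenylsilyloxy)-4,8-dimethyldeca-3,7-dienyl]furan | CC(C)(C)[Si](C)(C)OCC/C(C)=C/[C@@H](O[Si](c1ccccc1)(c1ccccc1)C(C)(C)C)C/C(C)=C/CCc1ccoc1 | intermediate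
14 | (3E,5S,7E)-5-(tert-butyldiphenylsilyloxy)-10-(furan-3-yl)-3,7-dimethyldeca-3,7-dien-1-ol | OCC/C(C)=C/[C@@H](O[Si](c1ccccc1)(c1ccccc1)C(C)(C)C)C/C(C)=C/CCc1ccoc1 | intermediate
15 | 3-[(3E,6S,7E)-6-(tert-butyldiphenylsilyloxy)-10-iodo-4,8-dimethyldeca-3,7-dienyl]furan | ICC/C(C)=C/[C@@H](O[Si](c1ccccc1)(c1ccccc1)C(C)(C)C)C/C(C)=C/CCc1ccoc1 | intermediate
16 | (S)-(+)-linalool, (3S)-3,7-dimethylocta-1,6-dien-3-ol | C=C[C@](O)(C)CCC=C(C)C | starting material
17 | (2S)-2-methyl-5-oxotetrahydrofuran-2-carboxylic acid | OC(=O)[C@]1(C)CCC(=O)O1 | intermediate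
18 | (2S)-2-methyl-5-oxotetrahydrofuran-2-carbonyl chloride | ClC(=O)[C@]1(C)CCC(=O)O1 | intermediate
19 | [(3E,5S,7E)-5-(tert-butyldiphenylsilyloxy)-10-(furan-3-yl)-3,7-dimethyldeca-3,7-dienyl]zinc iodide (formed in the flask) | I[Zn]CC/C(C)=C/[C@@H](O[Si](c1ccccc1)(c1ccccc1)C(C)(C)C)C/C(C)=C/CCc1ccoc1 | intermediate
20 | (5S)-5-[(4E,6S,8E)-6-(tert-butyldiphenylsilyloxy)-11-(furan-3-yl)-4,8-dimethylundeca-4,8-dienoyl]-5-methyldihydrofuran-2(3H)-one | O=C(CC/C(C)=C/[C@@H](O[Si](c1ccccc1)(c1ccccc1)C(C)(C)C)C/C(C)=C/CCc1ccoc1)[C@]1(C)CCC(=O)O1 | intermediate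
21 | (5S)-5-[(1R,4E,6S,8E)-6-(tert-butyldiphenylsilyloxy)-11-(furan-3-yl)-1-hydroxy-4,8-dimethylundeca-4,8-dienyl]-5-methyldihydrofuran-2(3H)-one | O[C@H](CC/C(C)=C/[C@@H](O[Si](c1ccccc1)(c1ccccc1)C(C)(C)C)C/C(C)=C/CCc1ccoc1)[C@]1(C)CCC(=O)O1 | intermediate
22 | (1R,4E,6S,8E)-6-(tert-butyldiphenylsilyloxy)-11-(furan-3-yl)-4,8-dimethyl-1-[(2S)-2-methyl-5-oxotetrahydrofuran-2-yl]undeca-4,8-dienyl acetate | CC(=O)O[C@H](CC/C(C)=C/[C@@H](O[Si](c1ccccc1)(c1ccccc1)C(C)(C)C)C/C(C)=C/CCc1ccoc1)[C@]1(C)CCC(=O)O1 | intermediate
23 | 15-acetylirciformonin B, (1R,4E,6S,8E)-11-(furan-3-yl)-6-hydroxy-4,8-dimethyl-1-[(2S)-2-methyl-5-oxotetrahydrofuran-2-yl]undeca-4,8-dienyl acetate | CC(=O)O[C@H](CC/C(C)=C/[C@@H](O)C/C(C)=C/CCc1ccoc1)[C@]1(C)CCC(=O)O1 | target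

Total step count: 15 steps.
Longest linear sequence: 12 steps (steps 1, 2, 3, 4, 5, 7, 8, 9, 12, 13, 14, 15, from compound 1 to compound 23).

Steps most likely to fail

Step 12 (key step). Zinc insertion may stay incomplete, the alkylzinc may be protonated before it is captured, or the hindered acylpalladium species may lose CO so that acyl transfer stalls. The fallback sets out from 18 and 15 and comes back at 20. Acid chloride 18 is reduced with LiAlH(OtBu)3 (THF, −78 °C) to (2S)-2-methyl-5-oxotetrahydrofuran-2-carbaldehyde F1. Iodide 15 is converted by iodine–lithium exchange (t-BuLi, Et2O, −78 °C) into the primary alkyllithium F2, which is added to F1 at −78 °C, where the aldehyde should react far faster than the lactone, to give the C15-epimeric carbinols F3. Dess–Martin periodinane then oxidises F3 to ketone 20.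

Step 13. Facial discrimination may be insufficient, because the oxazaborolidine has to tell the quaternary C16 flank from the methylene flank against whatever bias the C16 centre exerts, and the borane may slowly hydroborate the trisubstituted alkenes. The fallback sets out from 18 and 15 and comes back at 21; it sets C15 during C–C bond formation instead of by reduction. Acid chloride 18 is reduced with LiAlH(OtBu)3 to the aldehyde (2S)-2-methyl-5-oxotetrahydrofuran-2-carbaldehyde F4 (the same structure as in the first fallback). Iodide 15 is converted with Mg in Et2O into the Grignard reagent F5 and transmetalated with Ti(OiPr)4 to the alkyltitanium triisopropoxide F6. F6 is added to F4 in the presence of a catalytic titanium complex of a 3-aryl-H8-BINOL ligand (catalytic enantioselective alkylation of aldehydes). The ligand enantiomer is chosen for attack on the Re face of the formyl group, which should give 21 directly.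

Step 5 in the order of risk, step 3 in the route (propargylation). Enantioselectivity may be low or turnover slow with the β,β-disubstituted enal, and the acid catalyst may partly remove the primary silyl ether. The fallback sets out from 5 and comes back at 6. Zinc-mediated Barbier propargylation with propargyl bromide (Zn, THF/aqueous NH4Cl) gives the racemic alcohol F7. Lipase-catalysed kinetic resolution (Burkholderia cepacia lipase, vinyl acetate) should acetylate the R enantiomer to the acetate F8 and leave the S alcohol 6, which is separated by chromatography.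

Further compounds
F1 | step 12 | (2S)-2-methyl-5-oxotetrahydrofuran-2-carbaldehyde | O=C[C@]1(C)CCC(=O)O1
F2 | step 12 | [(3E,5S,7E)-5-(tert-butyldiphenylsilyloxy)-10-(furan-3-yl)-3,7-dimethyldeca-3,7-dienyl]lithium | [Li]CC/C(C)=C/[C@@H](O[Si](c1ccccc1)(c1ccccc1)C(C)(C)C)C/C(C)=C/CCc1ccoc1
F3 | step 12 | (5S)-5-[(4E,6S,8E)-6-(tert-butyldiphenylsilyloxy)-11-(furan-3-yl)-1-hydroxy-4,8-dimethylundeca-4,8-dienyl]-5-methyldihydrofuran-2(3H)-one as a mixture of C15 epimers | OC(CC/C(C)=C/[C@@H](O[Si](c1ccccc1)(c1ccccc1)C(C)(C)C)C/C(C)=C/CCc1ccoc1)[C@]1(C)CCC(=O)O1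
F4 | step 13 | (2S)-2-methyl-5-oxotetrahydrofuran-2-carbaldehyde | O=C[C@]1(C)CCC(=O)O1
F5 | step 13 | [(3E,5S,7E)-5-(tert-butyldiphenylsilyloxy)-10-(furan-3-yl)-3,7-dimethyldeca-3,7-dienyl]magnesium iodide | I[Mg]CC/C(C)=C/[C@@H](O[Si](c1ccccc1)(c1ccccc1)C(C)(C)C)C/C(C)=C/CCc1ccoc1
F6 | step 13 | [(3E,5S,7E)-5-(tert-butyldiphenylsilyloxy)-10-(furan-3-yl)-3,7-dimethyldeca-3,7-dienyl]titanium triisopropoxide | CC(C)O[Ti](OC(C)C)(OC(C)C)CC/C(C)=C/[C@@H](O[Si](c1ccccc1)(c1ccccc1)C(C)(C)C)C/C(C)=C/CCc1ccoc1
F7 | step 3 | (5E)-8-(tert-butyldimethylsilyloxy)-6-methyloct-5-en-1-yn-4-ol, racemic | CC(C)(C)[Si](C)(C)OCC/C(C)=C/C(O)CC#C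
F8 | step 3 | (4R,5E)-8-(tert-butyldimethylsilyloxy)-6-methyloct-5-en-1-yn-4-yl acetate | CC(C)(C)[Si](C)(C)OCC/C(C)=C/[C@H](OC(C)=O)CC#C
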